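**Retrosynthetic overview**
The ten ring carbons are read as a 3-methylcyclohex-2-enone (C5–C10, carrying C7, C8, C9; germacrane numbering) plus 1-methylcyclobutene (C1–C4), joined at C4–C5 and C1–C10. An enone–cyclobutene [2+2] photocycloaddition gives a bicyclo[2.2.0]hexane (C1, C2, C3, C4, C5, C10) fused to the six-membered ring.
Thermal cleavage of C5–C10 and C1–C4 then unveils the ten-membered ring as a 1(10),4-dien-6-one.
Ring order: dioxolane-protected cyclohexenone (C8, C9 from toluene cis-dihydrodiol; C7 by enolate alkylation) → cyclobutane (key step) → ten-membered ring → 8,12-γ-lactone → 4,5-epoxide.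
Late disconnections: C6 ester by Mitsunobu inversion; epoxide by C6-hydroxyl-directed epoxidation of the 4E olefin (made from the 4Z enone by stannyl addition/oxidative destannylation); C11=C13 by Mannich methylenation; C10–H by diimide reduction of C1=C10.

Key step: step 6

Remark: the cis-fused photoadduct is expected to open through a chair cyclohexane-1,4-diyl to the cis,trans-dienone with C1=C10 E and the enone C4=C5 Z; the route is written for this isomer, and steps 11–12 correct the C4=C5 geometry.

**Route**

Step 1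
Reactants: 1 (1S,2R)-3-methylcyclohexa-3,5-diene-1,2-diol
Product: 2 (3aR,7aS)-2,2,4-trimethyl-3a,7a-dihydro-1,3-benzodioxole
Conditions: 2,2-dimethoxypropane, TsOH (cat.), acetone, 0 °C
Reagents that add atoms: 2,2-dimethoxypropane, COC(C)(C)OC
Why: Acid-catalysed transketalisation closes the acetonide on the cis-diol without touching either stereocentre.

Step 2
Reactants: 2 (3aR,7aS)-2,2,4-trimethyl-3a,7a-dihydro-1,3-benzodioxole
Product: 3 (3aR,7aS)-2,2,4-trimethyl-3a,6,7,7a-tetrahydro-1,3-benzodioxole
Conditions: KO2CN=NCO2K, AcOH, MeOH, 0 °C → rt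
Reagents that add atoms: none
Why: Diimide reduction (concerted syn transfer of H2) is very sensitive to substitution, so the disubstituted C6=C7 bond is saturated and the trisubstituted C5=C10 bond is kept, as known for arene cis-dihydrodiol acetonides.

Step 3
Reactants: 3 (3aR,7aS)-2,2,4-trimethyl-3a,6,7,7a-tetrahydro-1,3-benzodioxole
Product: 4 (3aS,7aR)-2,2,7-trimethyl-3a,7a-dihydro-1,3-benzodioxol-5(4H)-one
Conditions: CrO3, 3,5-dimethylpyrazole, CH2Cl2, −20 °C
Reagents that add atoms: chromium trioxide, O=[Cr](=O)=O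
Why: Allylic oxidation by the CrO3·3,5-dimethylpyrazole complex at the only allylic methylene (C6) gives the enone; oxygen delivered at the tertiary allyl terminus C10 would return to C6 by allyl chromate [3,3] shift, so both paths converge.

Step 4
Reactants: 4 (3aS,7aR)-2,2,7-trimethyl-3a,7a-dihydro-1,3-benzodioxol-5(4H)-one; 5 methyl bromoacetate
Product: 7 methyl 2-[(3aS,4S,7aR)-2,2,7-trimethyl-5-oxo-3a,4,5,7a-tetrahydro-1,3-benzodioxol-4-yl]acetate, via lithium dienolate 6 (not isolated)
Conditions: LiN(i-Pr)2 (LDA), THF, −78 °C; then 5, DMPU, −78 → −50 °C; AcOH quench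
Reagents that add atoms: none
Why: Kinetic α'-deprotonation at C7 and SN2 alkylation of the cross-conjugated lithium dienolate, the electrophile entering anti to the adjacent C8–O bond of the cis-fused dioxolane (C7 arm trans to O8); low temperature suppresses β-alkoxide elimination.

Step 5
Reactants: 8 methylenecyclobutane
Product: 9 1-methylcyclobutene
Conditions: KOt-Bu (cat.), DMSO, 70 °C; fractional distillation
Reagents that add atoms: none
Why: Base-catalysed prototropic isomerisation of the exocyclic alkene to the more stable trisubstituted endocyclic isomer, which is separated by distillation.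

Step 6
Reactants: 7 methyl 2-[(3aS,4S,7aR)-2,2,7-trimethyl-5-oxo-3a,4,5,7a-tetrahydro-1,3-benzodioxol-4-yl]acetate; 9 1-methylcyclobutene
Product: 10 cis-anti-cis 6-4-4 photoadduct (new bonds C4–C5 and C1–C10; cyclobutane anti to the dioxolane; C8/C9 acetonide and C7 CH2CO2Me arm retained)
Conditions: hν (350 nm, Pyrex), 9 (10 equiv), CH2Cl2, −40 °C; filtration through basic Al2O3
Reagents that add atoms: none
Why: n→π* excitation and intersystem crossing give the enone triplet, which bonds through its β-carbon C10 to the unsubstituted cyclobutene carbon C1 to give a triplet 1,4-biradical (α-keto radical at C5, tertiary cyclobutyl radical at C4) that closes after spin inversion; this is the enone–alkene [2+2] photocycloaddition, closest to the known head-to-head additions of 1-methylcyclobutene to 3-methylcyclohex-2-enones. The one new ring, the cyclobutane C1–C4–C5–C10, closes by radical recombination of that biradical (a stepwise formal [2+2]) and forms the bicyclo[2.2.0]hexane together with the cyclobutene ring. C1 and C4 are cis because they were the cyclobutene double bond; C5 and C10 end cis-fused because any trans-fused isomer epimerises at C5 (α to the ketone) on basic alumina; the new bonds form anti to the C9 oxygen of the dioxolane, which shields that face next to C10; the cyclobutene ring turns away from the six-membered ring (exo), giving the cis-anti-cis adduct. The selectivity the route needs is regiochemical (C4 to C5, methyl groups 1,3 on the new ring), because the four new stereocentres become sp2 again in step 7 and the facial outcome only decides which diyl conformer is entered there. It is secured by the biradical from C10–C1 bonding carrying its radical on the tertiary C4, while the alternative biradical (bond C5–C1, radicals at C10 and C4) would have to join two fully substituted carbons and reverts to the reactants. The large excess of volatile alkene at low temperature suppresses enone dimerisation.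

Step 7
Reactants: 10 cis-anti-cis 6-4-4 photoadduct
Product: 11 methyl (1(10)E,4Z)-8,9-isopropylidenedioxy-6-oxo-13-norgermacra-1(10),4-dien-12-oate
Conditions: PhMe (0.01 M, degassed), sealed silylated tube, 180 °C
Reagents that add atoms: none
Why: Thermal cycloreversion of the bicyclo[2.2.0]hexane (homolysis of C1–C4 to a cyclohexane-1,4-diyl, then cleavage of C5–C10; known for enone–cyclobutene photoadducts); because the trans-diequatorial C7 arm and C8 oxygen hold the chair in which C9 is equatorial and C6 axial on the diyl ring, the cis-fused adduct should give the cis,trans-dienone with C1=C10 E and C4=C5 Z, an isomer much less prone to Cope rearrangement than the trans,trans one.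

Step 8
Reactants: 11 methyl (1(10)E,4Z)-8,9-isopropylidenedioxy-6-oxo-13-norgermacra-1(10),4-dien-12-oate
Product: 12 methyl (4Z,10R)-8,9-isopropylidenedioxy-6-oxo-13-norgermacr-4-en-12-oate
Conditions: KO2CN=NCO2K (excess), AcOH, CH2Cl2/MeOH, 0 °C → rt
Reagents that add atoms: none
Why: Diimide, a non-coordinating reagent whose rate follows strain release, should add H2 syn to the strained E C1=C10 bond and spare the unstrained conjugated Z-enone; in the crossed conformer in which the diene is formed (kept populated by the trans C7/C8 substituents) the inner lobe at C10 faces C5, so hydrogen arrives on the face opposite that from which C5 departed and C10 gets its methyl erythro to O9, as in the target.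

Step 9
Reactants: 12 methyl (4Z,10R)-8,9-isopropylidenedioxy-6-oxo-13-norgermacr-4-en-12-oate
Product: 14 (4Z,10R)-9-hydroxy-6-oxo-13-norgermacr-4-en-12,8-olide, via dihydroxy ester 13 (not isolated)
Conditions: 1 M HCl, THF, rt; then TsOH·H2O (cat.), PhMe, 40 °C
Reagents that add atoms: none
Why: Acid hydrolysis of the acetonide and acid-catalysed lactonisation of the γ-hydroxy ester onto the C8 hydroxyl (five-membered ring favoured over the δ-lactone to O9) give the trans-fused 8,12-lactone; the step is placed here because the Z-enone is the stable isomer and cannot be damaged by acid.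

Step 10
Reactants: 14 (4Z,10R)-9-hydroxy-6-oxo-13-norgermacr-4-en-12,8-olide
Product: 15 (4Z,10R)-9-(tert-butyldimethylsilyloxy)-6-oxo-13-norgermacr-4-en-12,8-olide
Conditions: TBSOTf, 2,6-lutidine, CH2Cl2, −78 °C
Reagents that add atoms: tert-butyldimethylsilyl trifluoromethanesulfonate, CC(C)(C)[Si](C)(C)OS(=O)(=O)C(F)(F)F
Why: Silylation of the only free hydroxyl (C9) using a hindered, non-nucleophilic base, so that the base-sensitive β-acyloxy ketone is not enolised.

Step 11
Reactants: 15 (4Z,10R)-9-(tert-butyldimethylsilyloxy)-6-oxo-13-norgermacr-4-en-12,8-olide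
Product: 17 (10R)-9-(tert-butyldimethylsilyloxy)-6-oxo-4-(trimethylstannyl)-13-norgermacran-12,8-olide (C4 epimers), via lithium stannyl enolate 16 (not isolated)
Conditions: Me3SnLi, THF, −78 °C; NH4Cl (aq)
Reagents that add atoms: trimethylstannyllithium, [Li][Sn](C)(C)C
Why: Conjugate addition of the stannyl anion to the β,β-disubstituted enone (fast at −78 °C, faster than attack on the lactone) gives the regiodefined C5=C6 enolate, protonated on work-up; the C4 configuration is inconsequential because C4 becomes sp2 again.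

Step 12
Reactants: 17 (10R)-9-(tert-butyldimethylsilyloxy)-6-oxo-4-(trimethylstannyl)-13-norgermacran-12,8-olide
Product: 18 (4E,10R)-9-(tert-butyldimethylsilyloxy)-6-oxo-13-norgermacr-4-en-12,8-olide
Conditions: CrO3·2C5H5N (Collins reagent), CH2Cl2, 0 °C → rt
Reagents that add atoms: none
Why: Oxidative destannylation of a β-stannyl ketone to the enone, the known way to turn a Z-cyclodecenone into its less stable E isomer; tin and the C5 leaving group should depart anti-periplanar from the extended ring conformer with C3 and C6 anti, and the neutral medium does not allow re-equilibration.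

Step 13
Reactants: 18 (4E,10R)-9-(tert-butyldimethylsilyloxy)-6-oxo-13-norgermacr-4-en-12,8-olide
Product: 19 (4E,10R)-9-(tert-butyldimethylsilyloxy)-6-epi-6-hydroxy-13-norgermacr-4-en-12,8-olide (O6 cis to the C7–C11 bond)
Conditions: NaBH4, CeCl3·7H2O, MeOH, −78 °C; AcOH quench
Reagents that add atoms: none
Why: Luche 1,2-reduction in which hydride attacks the peripheral face of the ketone anti to the ring bond C7–C8 with C11 flanking the carbonyl oxygen (Felkin–Anh), which should give the C6 alcohol erythro to C11, the epimer needed to steer the epoxidation; low temperature prevents translactonisation and β-elimination.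

Step 14
Reactants: 19 (4E,10R)-9-(tert-butyldimethylsilyloxy)-6-epi-6-hydroxy-13-norgermacr-4-en-12,8-olide
Product: 20 (4E,10R)-9-(tert-butyldimethylsilyloxy)-6-epi-6-(triethylsilyloxy)-13-norgermacr-4-en-12,8-olide
Conditions: TESCl, imidazole, DMF, 0 °C
Reagents that add atoms: chlorotriethylsilane, CC[Si](Cl)(CC)CC
Why: Silylation of the allylic alcohol as the labile triethylsilyl ether, so that no O–H is present in the enolate step.

Step 15
Reactants: 20 (4E,10R)-9-(tert-butyldimethylsilyloxy)-6-epi-6-(triethylsilyloxy)-13-norgermacr-4-en-12,8-olide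
Product: 24 (4E)-9-(tert-butyldimethylsilyloxy)-6-epi-6-(triethylsilyloxy)germacra-4,11(13)-dien-12,8-olide, via lithium lactone enolate 21 (not isolated), via Mannich base 22 (not isolated), via trimethylammonium iodide 23 (not isolated)
Conditions: LiN(i-Pr)2, THF, −78 °C; CH2=NMe2+ I−, −78 °C → rt; MeI, THF/MeOH, rt; NaHCO3 (aq), EtOAc
Reagents that add atoms: dimethyl(methylidene)ammonium iodide (Eschenmoser's salt), C=[N+](C)C.[I-]
Why: α-Methylenation of the lactone by the Mannich sequence (lactone enolate plus iminium salt, N-methylation, base-induced loss of trimethylamine); with C6 at the alcohol oxidation level the only acidic C–H is at C11.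

Step 16
Reactants: 24 (4E)-9-(tert-butyldimethylsilyloxy)-6-epi-6-(triethylsilyloxy)germacra-4,11(13)-dien-12,8-olide
Product: 25 (4E)-9-(tert-butyldimethylsilyloxy)-6-epi-6-hydroxygermacra-4,11(13)-dien-12,8-olide
Conditions: PPTS (cat.), MeOH, 0 °C
Reagents that add atoms: none
Why: Acid-catalysed methanolysis removes the allylic triethylsilyl ether selectively beside the hindered tert-butyldimethylsilyl ether; oxa-Michael closure of O6 onto C13 would be 5-endo and is not expected.

Step 17
Reactants: 25 (4E)-9-(tert-butyldimethylsilyloxy)-6-epi-6-hydroxygermacra-4,11(13)-dien-12,8-olide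
Product: 26 (4R,5R)-9-(tert-butyldimethylsilyloxy)-4,5-epoxy-6-epi-6-hydroxygermacr-11(13)-en-12,8-olide
Conditions: VO(acac)2 (cat.), t-BuOOH, CH2Cl2, 0 °C
Reagents that add atoms: tert-butyl hydroperoxide, CC(C)(C)OO
Why: Hydroxyl-directed epoxidation by the vanadium alkoxide–peroxide complex of the electron-rich trisubstituted E olefin (the α-methylene lactone is inert); A(1,3) strain between C15 and C6 puts H6 in the olefin plane, so oxygen is delivered syn to O6 on the exposed face (threo), setting C4 and C5 as in the target and keeping the E geometry as the trans-epoxide.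

Step 18
Reactants: 26 (4R,5R)-9-(tert-butyldimethylsilyloxy)-4,5-epoxy-6-epi-6-hydroxygermacr-11(13)-en-12,8-olide; 27 3-methylbut-2-enoic acid
Product: 28 (4R,5R,6R)-9-(tert-butyldimethylsilyloxy)-4,5-epoxy-6-(3-methylbut-2-enoyloxy)germacr-11(13)-en-12,8-olide
Conditions: PPh3, DIAD, 27, PhMe, 0 °C → rt
Reagents that add atoms: none
Why: Mitsunobu esterification, in which SN2 displacement of the C6 alkoxyphosphonium by 3-methylbut-2-enoate inverts C6 and turns the threo epoxy alcohol into the erythro ester of the target (inversion of secondary 2,3-epoxy alcohols under these conditions is known); C9 is silylated.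

Step 19
Reactants: 28 (4R,5R,6R)-9-(tert-butyldimethylsilyloxy)-4,5-epoxy-6-(3-methylbut-2-enoyloxy)germacr-11(13)-en-12,8-olide
Product: 29 (4R,5R,6R,7S,8S,9R,10R)-4,5-epoxy-9-hydroxy-6-(3-methylbut-2-enoyloxy)germacr-11(13)-en-12,8-olide (CNP0119422.1)
Conditions: HF·pyridine, pyridine, THF, 0 °C
Reagents that add atoms: none
Why: Fluoride-mediated desilylation under pyridine-buffered conditions, which should leave the epoxide, the enoate and the α-methylene lactone intact, frees the C9 hydroxyl.

**Compound list**
1 | (1S,2R)-3-methylcyclohexa-3,5-diene-1,2-diol | CC1=CC=C[C@H](O)[C@@H]1O | starting material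
2 | (3aR,7aS)-2,2,4-trimethyl-3a,7a-dihydro-1,3-benzodioxole | CC1=CC=C[C@@H]2OC(C)(C)O[C@H]12 | intermediate
3 | (3aR,7aS)-2,2,4-trimethyl-3a,6,7,7a-tetrahydro-1,3-benzodioxole | CC1=CCC[C@@H]2OC(C)(C)O[C@H]12 | intermediate
4 | (3aS,7aR)-2,2,7-trimethyl-3a,7a-dihydro-1,3-benzodioxol-5(4H)-one | CC1=CC(=O)C[C@@H]2OC(C)(C)O[C@H]12 | intermediate
5 | methyl bromoacetate | COC(=O)CBr | starting material
6 | lithium dienolate of 4 (C6=C7 enolate) | CC1=CC([O-])=C[C@@H]2OC(C)(C)O[C@H]12.[Li+] | intermediate
7 | methyl 2-[(3aS,4S,7aR)-2,2,7-trimethyl-5-oxo-3a,4,5,7a-tetrahydro-1,3-benzodioxol-4-yl]acetate | CC1=CC(=O)[C@@H](CC(=O)OC)[C@@H]2OC(C)(C)O[C@H]12 | intermediate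
8 | methylenecyclobutane | C=C1CCC1 | starting material
9 | 1-methylcyclobutene | CC1=CCC1 | intermediate
10 | cis-anti-cis 6-4-4 photoadduct (C4–C5 and C1–C10 bonds; cyclobutane anti to the dioxolane) | O=C1[C@@H](CC(=O)OC)[C@@H]2OC(C)(C)O[C@@H]2[C@@]3(C)[C@@H]4CC[C@]4(C)[C@@H]13 | intermediate
11 | methyl (1(10)E,4Z)-8,9-isopropylidenedioxy-6-oxo-13-norgermacra-1(10),4-dien-12-oate | C/C1=C\CC/C(C)=C\C(=O)[C@@H](CC(=O)OC)[C@@H]2OC(C)(C)O[C@H]12 | intermediate
12 | methyl (4Z,10R)-8,9-isopropylidenedioxy-6-oxo-13-norgermacr-4-en-12-oate | C[C@@H]1CCC/C(C)=C\C(=O)[C@@H](CC(=O)OC)[C@@H]2OC(C)(C)O[C@H]12 | intermediate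
13 | methyl (4Z,10R)-8,9-dihydroxy-6-oxo-13-norgermacr-4-en-12-oate | C[C@@H]1CCC/C(C)=C\C(=O)[C@@H](CC(=O)OC)[C@H](O)[C@@H]1O | intermediate
14 | (4Z,10R)-9-hydroxy-6-oxo-13-norgermacr-4-en-12,8-olide | C1C(=O)O[C@@H]2[C@H](O)[C@H](C)CCC/C(C)=C\C(=O)[C@@H]12 | intermediate
15 | (4Z,10R)-9-(tert-butyldimethylsilyloxy)-6-oxo-13-norgermacr-4-en-12,8-olide | C1C(=O)O[C@@H]2[C@H](O[Si](C)(C)C(C)(C)C)[C@H](C)CCC/C(C)=C\C(=O)[C@@H]12 | intermediate
16 | lithium C5=C6 enolate of the 4-trimethylstannyl ketone | C1C(=O)O[C@@H]2[C@H](O[Si](C)(C)C(C)(C)C)[C@H](C)CCCC(C)([Sn](C)(C)C)C=C([O-])[C@@H]12.[Li+] | intermediate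
17 | (10R)-9-(tert-butyldimethylsilyloxy)-6-oxo-4-(trimethylstannyl)-13-norgermacran-12,8-olide (C4 epimers) | C1C(=O)O[C@@H]2[C@H](O[Si](C)(C)C(C)(C)C)[C@H](C)CCCC(C)([Sn](C)(C)C)CC(=O)[C@@H]12 | intermediate
18 | (4E,10R)-9-(tert-butyldimethylsilyloxy)-6-oxo-13-norgermacr-4-en-12,8-olide | C1C(=O)O[C@@H]2[C@H](O[Si](C)(C)C(C)(C)C)[C@H](C)CCC/C(C)=C/C(=O)[C@@H]12 | intermediate
19 | (4E,10R)-9-(tert-butyldimethylsilyloxy)-6-epi-6-hydroxy-13-norgermacr-4-en-12,8-olide | C1C(=O)O[C@@H]2[C@H](O[Si](C)(C)C(C)(C)C)[C@H](C)CCC/C(C)=C/[C@@H](O)[C@@H]12 | intermediate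
20 | (4E,10R)-9-(tert-butyldimethylsilyloxy)-6-epi-6-(triethylsilyloxy)-13-norgermacr-4-en-12,8-olide | C1C(=O)O[C@@H]2[C@H](O[Si](C)(C)C(C)(C)C)[C@H](C)CCC/C(C)=C/[C@@H](O[Si](CC)(CC)CC)[C@@H]12 | intermediate
21 | lithium C11=C12 enolate of lactone 20 | C1=C([O-])O[C@@H]2[C@H](O[Si](C)(C)C(C)(C)C)[C@H](C)CCC/C(C)=C/[C@@H](O[Si](CC)(CC)CC)[C@@H]12.[Li+] | intermediate
22 | 13-(dimethylamino) Mannich base of lactone 20 (C11 epimers) | CN(C)CC1C(=O)O[C@@H]2[C@H](O[Si](C)(C)C(C)(C)C)[C@H](C)CCC/C(C)=C/[C@@H](O[Si](CC)(CC)CC)[C@@H]12 | intermediate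
23 | 13-(trimethylammonio) lactone iodide | C[N+](C)(C)CC1C(=O)O[C@@H]2[C@H](O[Si](C)(C)C(C)(C)C)[C@H](C)CCC/C(C)=C/[C@@H](O[Si](CC)(CC)CC)[C@@H]12.[I-] | intermediate
24 | (4E)-9-(tert-butyldimethylsilyloxy)-6-epi-6-(triethylsilyloxy)germacra-4,11(13)-dien-12,8-olide | C=C1C(=O)O[C@@H]2[C@H](O[Si](C)(C)C(C)(C)C)[C@H](C)CCC/C(C)=C/[C@@H](O[Si](CC)(CC)CC)[C@@H]12 | intermediate
25 | (4E)-9-(tert-butyldimethylsilyloxy)-6-epi-6-hydroxygermacra-4,11(13)-dien-12,8-olide | C=C1C(=O)O[C@@H]2[C@H](O[Si](C)(C)C(C)(C)C)[C@H](C)CCC/C(C)=C/[C@@H](O)[C@@H]12 | intermediate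
26 | (4R,5R)-9-(tert-butyldimethylsilyloxy)-4,5-epoxy-6-epi-6-hydroxygermacr-11(13)-en-12,8-olide | C=C1C(=O)O[C@@H]2[C@H](O[Si](C)(C)C(C)(C)C)[C@H](C)CCC[C@@]3(C)O[C@@H]3[C@@H](O)[C@@H]12 | intermediate
27 | 3-methylbut-2-enoic acid | CC(C)=CC(=O)O | starting material
28 | (4R,5R,6R)-9-(tert-butyldimethylsilyloxy)-4,5-epoxy-6-(3-methylbut-2-enoyloxy)germacr-11(13)-en-12,8-olide | C=C1C(=O)O[C@@H]2[C@H](O[Si](C)(C)C(C)(C)C)[C@H](C)CCC[C@@]3(C)O[C@@H]3[C@H](OC(=O)C=C(C)C)[C@@H]12 | intermediate
29 | (4R,5R,6R,7S,8S,9R,10R)-4,5-epoxy-9-hydroxy-6-(3-methylbut-2-enoyloxy)germacr-11(13)-en-12,8-olide | C=C1C(=O)O[C@@H]2[C@H](O)[C@H](C)CCC[C@@]3(C)O[C@@H]3[C@H](OC(=O)C=C(C)C)[C@@H]12 | target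

**Totals**
Total step count: 19. Longest linear sequence: 18 steps (steps 1–4 and 6–19 from diol 1; step 5 is a one-step side branch).

**Steps most likely to fail**

Step 7. The cyclohexane-1,4-diyl may partition the wrong way: cleavage of C2–C3 or opening to a trans,trans-dienone followed by Cope rearrangement would give a divinylcyclohexanone, the diyl may revert to enone plus cyclobutene, or it may enter the other chair and give the other cis,trans isomer. The fallback closes the lactone before the ring expansion, so that the trans-diequatorial γ-lactone locks the six-membered ring in the chair that leads to the 1(10)E,4Z isomer. It sets out from 10: aqueous HCl in THF removes the acetonide to give dihydroxy ester photoadduct F1, TsOH in toluene lactonises it to hydroxy lactone photoadduct F2, and TBSOTf with 2,6-lutidine gives silyl ether photoadduct F3. Thermolysis of F3 at 180 °C should give dienone lactone F4, and diimide reduction of its C1=C10 bond returns the route at 15.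

Step 12. The oxidative destannylation may eliminate through the folded ring conformer, or the strained E-enone may re-equilibrate through reversible conjugate addition, so that the more stable Z-enone is returned. The fallback replaces addition–elimination by direct photochemical Z → E isomerisation of the enone. It sets out from 15: irradiation at 350 nm in benzene establishes a photostationary Z/E mixture, the E isomer is separated and the Z isomer re-irradiated, and the route is rejoined at 18.

Step 8. Diimide may react too slowly with the trisubstituted olefin, may reduce the enone C4=C5 in competition, or may add to the other face of C1=C10 if another ring conformer reacts. The fallback masks the enone as the β-stannyl ketone before a conventional catalytic hydrogenation. It sets out from 11: aqueous HCl in THF gives dienone dihydroxy ester F5, TsOH closes dienone hydroxy lactone F6, and TBSOTf with 2,6-lutidine gives dienone lactone F4. Me3SnLi at −78 °C adds to the enone through stannyl dienyl enolate F7 and, after NH4Cl, gives unsaturated stannyl ketone F8, in which C1=C10 is the only olefin. Hydrogenation (H2, Pd/C, EtOAc) on the exposed face of the E olefin returns the route at 17; the C10 configuration would have to be confirmed at that point.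

**Further compounds**
F1 | step 7 | dihydroxy ester photoadduct | O=C1[C@@H](CC(=O)OC)[C@H](O)[C@H](O)[C@@]2(C)[C@@H]3CC[C@]3(C)[C@@H]12
F2 | step 7 | hydroxy lactone photoadduct | O=C1[C@H]2CC(=O)O[C@@H]2[C@H](O)[C@@]3(C)[C@@H]4CC[C@]4(C)[C@@H]13
F3 | step 7 | silyl ether photoadduct (9-O-TBS lactone) | O=C1[C@H]2CC(=O)O[C@@H]2[C@H](O[Si](C)(C)C(C)(C)C)[C@@]3(C)[C@@H]4CC[C@]4(C)[C@@H]13
F4 | step 7 | (1(10)E,4Z)-9-(tert-butyldimethylsilyloxy)-6-oxo-13-norgermacra-1(10),4-dien-12,8-olide | C1C(=O)O[C@@H]2[C@H](O[Si](C)(C)C(C)(C)C)/C(C)=C/CC/C(C)=C\C(=O)[C@@H]12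
F5 | step 8 | methyl (1(10)E,4Z)-8,9-dihydroxy-6-oxo-13-norgermacra-1(10),4-dien-12-oate | C/C1=C\CC/C(C)=C\C(=O)[C@@H](CC(=O)OC)[C@H](O)[C@@H]1O
F6 | step 8 | (1(10)E,4Z)-9-hydroxy-6-oxo-13-norgermacra-1(10),4-dien-12,8-olide | C1C(=O)O[C@@H]2[C@H](O)/C(C)=C/CC/C(C)=C\C(=O)[C@@H]12
F7 | step 8 | lithium C5=C6 enolate of the unsaturated stannyl ketone | C1C(=O)O[C@@H]2[C@H](O[Si](C)(C)C(C)(C)C)/C(C)=C/CCC(C)([Sn](C)(C)C)C=C([O-])[C@@H]12.[Li+]
F8 | step 8 | (1(10)E)-9-(tert-butyldimethylsilyloxy)-6-oxo-4-(trimethylstannyl)-13-norgermacr-1(10)-en-12,8-olide | C1C(=O)O[C@@H]2[C@H](O[Si](C)(C)C(C)(C)C)/C(C)=C/CCC(C)([Sn](C)(C)C)CC(=O)[C@@H]12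
F0 | step 12 | none | none
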